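Everything rests on disconnecting the C6–C7 bond of the 5,6,7,8-tetrahydroquinoline: the carbocycle is traced back to a five-membered cyclopenta[b]pyridin-5-ol whose carbinol carbon carries a 1-(3,4-dimethoxyphenyl)alkenyl group. Protonation of that alkene and a 1,2-shift of the ring CH2 enlarge the ring, unveil a C5 ketone and set the quaternary stereocentre C6 in a single operation. The feature exploited is the position of C6 (quinoline numbering): it bears the dimethoxyphenyl ring and lies between the pyridine-bound C5 and the CH2 at C7, so positive charge at C6 is aryl-stabilised and draws C7 over from C5. The precursor is a racemic tertiary alcohol with an (E)-aryl alkene ending in a sulfonamide-protected CH2–N(Me) group.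

Key step: step 5

Remarks on the chemistry (one line each)
- Configuration: C6 is S in the target and in 10–17; the CIP ranking changes when C5 goes from C=O or CH–O to CH2, but the descriptor and the spatial arrangement stay the same, and no bond to C6 is touched after step 5.
- Nitrogen group: the amine is carried as its 2-(trimethylsilyl)ethanesulfonyl (SES) amide, which is as non-basic and non-nucleophilic as an arenesulfonamide but is removed by fluoride, so no electron-transfer reductant is needed next to the pyridine.
- Aryl introduction: alkoxide-directed arylmagnesiation of 5 would be one step shorter, but it places magnesium on the carbon next to CH2–N(SO2R), from which the sulfonamide can be expelled to give an allene; tin is therefore put on the carbinol-bearing carbon and the aryl group is coupled there.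
- Pyridine basicity: the pyridine would neutralise a catalytic chiral acid, so it is protonated beforehand with exactly one equivalent of triflimide; the pyridinium ring also blocks aryl migration.
- Assumption: the sense of induction of the chiral acid cannot be predicted, so the catalyst antipode that should give (S)-10 is chosen in a pilot run.

Step 1
Reactants: 1 N-methylprop-2-yn-1-amine (N-methylpropargylamine)
Product: 2 N-methyl-N-(prop-2-yn-1-yl)-2-(trimethylsilyl)ethane-1-sulfonamide
Conditions: SESCl (1.1 equiv), Et3N (1.5 equiv), CH2Cl2, 0 °C → rt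
Reagents that add atoms: 2-(trimethylsilyl)ethanesulfonyl chloride, C[Si](C)(C)CCS(=O)(=O)Cl
Why: N-sulfonylation of a secondary amine with a sulfonyl chloride and an amine base is fast and leaves the terminal alkyne untouched; no stereocentre is formed.

Step 2
Reactants: 2 N-methyl-N-(prop-2-yn-1-yl)-2-(trimethylsilyl)ethane-1-sulfonamide; 3 6,7-dihydro-5H-cyclopenta[b]pyridin-5-one
Product: 5 rac-N-[3-(5-hydroxy-6,7-dihydro-5H-cyclopenta[b]pyridin-5-yl)prop-2-yn-1-yl]-N-methyl-2-(trimethylsilyl)ethane-1-sulfonamide, via lithium acetylide 4 (not isolated)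
Conditions: n-BuLi (1.05 equiv), THF, −78 °C; then 3, −78 → −20 °C; aq. NH4Cl
Reagents that add atoms: none
Why: 1,2-addition of a lithium acetylide to the ketone (alkynylation) should outrun enolisation at low temperature and gives the tertiary propargylic alcohol as a racemate, which is acceptable because this centre becomes the carbonyl carbon in step 5.

Step 3
Reactants: 5 rac-N-[3-(5-hydroxy-6,7-dihydro-5H-cyclopenta[b]pyridin-5-yl)prop-2-yn-1-yl]-N-methyl-2-(trimethylsilyl)ethane-1-sulfonamide
Product: 6 rac-(Z)-N-[3-(5-hydroxy-6,7-dihydro-5H-cyclopenta[b]pyridin-5-yl)-3-(tributylstannyl)prop-2-en-1-yl]-N-methyl-2-(trimethylsilyl)ethane-1-sulfonamide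
Conditions: Bu3SnH (1.2 equiv, slow addition), [Cp*RuCl]4 (2.5 mol%), CH2Cl2, rt
Reagents that add atoms: tributyltin hydride, CCCC[SnH](CCCC)CCCC
Why: ruthenium-catalysed hydroxyl-directed trans-hydrostannation: hydrogen bonding of the free OH to the Ru–Cl unit should steer tin to the alkyne carbon next to the carbinol, and H and Sn are delivered to opposite sides, which fixes the Z geometry.

Step 4
Reactants: 6 rac-(Z)-N-[3-(5-hydroxy-6,7-dihydro-5H-cyclopenta[b]pyridin-5-yl)-3-(tributylstannyl)prop-2-en-1-yl]-N-methyl-2-(trimethylsilyl)ethane-1-sulfonamide; 7 4-iodo-1,2-dimethoxybenzene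
Product: 8 rac-(E)-N-[3-(3,4-dimethoxyphenyl)-3-(5-hydroxy-6,7-dihydro-5H-cyclopenta[b]pyridin-5-yl)prop-2-en-1-yl]-N-methyl-2-(trimethylsilyl)ethane-1-sulfonamide
Conditions: Pd(PPh3)4 (10 mol%), CuTC (1.5 equiv), [Bu4N][Ph2PO2] (1.5 equiv), DMF, rt
Reagents that add atoms: none
Why: Stille cross-coupling assisted by copper(I) carboxylate and a phosphinate tin scavenger runs under neutral, fluoride-free conditions that spare the SES group and proceeds with retention at the alkenyl carbon, so the Z stannane should give the E aryl alkene (aryl cis to CH2N).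

Step 5
Reactants: 8 rac-(E)-N-[3-(3,4-dimethoxyphenyl)-3-(5-hydroxy-6,7-dihydro-5H-cyclopenta[b]pyridin-5-yl)prop-2-en-1-yl]-N-methyl-2-(trimethylsilyl)ethane-1-sulfonamide
Product: 10 (S)-N-{2-[6-(3,4-dimethoxyphenyl)-5-oxo-5,6,7,8-tetrahydroquinolin-6-yl]ethyl}-N-methyl-2-(trimethylsilyl)ethane-1-sulfonamide, via pyridinium triflimide salt 9 (not isolated)
Conditions: HNTf2 (1.00 equiv), CH2Cl2, −40 °C; chiral IDPi Brønsted acid (10 mol%), −40 → 0 °C; aq. NaHCO3
Reagents that add atoms: none
Why: Proposed new method: one equivalent of triflimide (its anion is too weakly basic to deprotonate the chiral acid) first converts the pyridine into its pyridinium salt, the confined chiral acid then protonates the alkene CH to give a 3,4-dimethoxybenzyl cation, the cyclopentane CH2 aligned with the empty p orbital shifts from the carbinol carbon to the cationic carbon, and the oxocarbenium ion so formed gives up its O–H proton to the chiral anion, releasing the 5-ketone and the acid. The closest known reaction type is the chiral-acid-catalysed protio-semipinacol ring expansion of 1-(1-arylvinyl)cyclobutanols and the halonium-triggered semipinacol shift of related cycloalkanols; a cyclopentanol-to-cyclohexanone expansion of a stereogenic pyridine-fused carbinol has not been shown. The six-membered ring arises by one-carbon ring enlargement through a suprafacial 1,2-alkyl shift and not by cyclisation, so no Baldwin mode is involved. The C6 stereocentre is set by the chiral counter-anion, which remains hydrogen-bonded to the carbinol O–H and determines which face of the planar cation receives the migrating carbon. Two selectivities are needed: alkyl instead of aryl migration, secured because the protonated pyridine ring cannot bridge to a cation, and convergence of both carbinol enantiomers on one product enantiomer, possible because the carbinol centre ends as the carbonyl carbon and the aryl-stabilised cation lives long enough to rotate about the C–C+ bond before the shift. The SES sulfonamide is neither basic enough to bind the acid nor nucleophilic enough to trap the cation.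

Step 6
Reactants: 10 (S)-N-{2-[6-(3,4-dimethoxyphenyl)-5-oxo-5,6,7,8-tetrahydroquinolin-6-yl]ethyl}-N-methyl-2-(trimethylsilyl)ethane-1-sulfonamide
Product: 11 N-{2-[(6S)-6-(3,4-dimethoxyphenyl)-5-hydroxy-5,6,7,8-tetrahydroquinolin-6-yl]ethyl}-N-methyl-2-(trimethylsilyl)ethane-1-sulfonamide (both C5 epimers)
Conditions: NaBH4, MeOH, 0 °C → rt
Reagents that add atoms: none
Why: borohydride reduction of the pyridyl ketone (1,2-hydride addition) gives the C5 carbinol as an epimer mixture that does not matter because C5 becomes CH2 in step 8, while C6 has no α-hydrogen and cannot epimerise.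

Step 7
Reactants: 11 N-{2-[(6S)-6-(3,4-dimethoxyphenyl)-5-hydroxy-5,6,7,8-tetrahydroquinolin-6-yl]ethyl}-N-methyl-2-(trimethylsilyl)ethane-1-sulfonamide (both C5 epimers)
Product: 14 O-[(6S)-6-(3,4-dimethoxyphenyl)-6-(2-{methyl[2-(trimethylsilyl)ethanesulfonyl]amino}ethyl)-5,6,7,8-tetrahydroquinolin-5-yl] S-methyl carbonodithioate (both C5 epimers), via sodium alkoxide 12 (not isolated), via sodium xanthate 13 (not isolated)
Conditions: NaH, THF, 0 °C → rt; CS2; MeI (1.1 equiv), 0 °C
Reagents that add atoms: carbon disulfide, S=C=S; iodomethane, CI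
Why: xanthate formation (first stage of the Barton–McCombie deoxygenation) copes with hindered alcohols because the alkoxide adds to CS2, and the soft dithiocarbonate sulfur is methylated far faster than the pyridine nitrogen when iodomethane is kept near one equivalent.

Step 8
Reactants: 14 O-[(6S)-6-(3,4-dimethoxyphenyl)-6-(2-{methyl[2-(trimethylsilyl)ethanesulfonyl]amino}ethyl)-5,6,7,8-tetrahydroquinolin-5-yl] S-methyl carbonodithioate (both C5 epimers)
Product: 15 (S)-N-{2-[6-(3,4-dimethoxyphenyl)-5,6,7,8-tetrahydroquinolin-6-yl]ethyl}-N-methyl-2-(trimethylsilyl)ethane-1-sulfonamide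
Conditions: Bu3SnH, AIBN (cat.), PhMe, 110 °C
Reagents that add atoms: none
Why: Barton–McCombie radical deoxygenation: the stannyl radical adds to C=S, β-scission gives a pyridine-stabilised secondary benzylic radical at C5 that is reduced by Bu3SnH, and with no hydrogen on C6 neither Chugaev elimination nor epimerisation can intervene.

Step 9
Reactants: 15 (S)-N-{2-[6-(3,4-dimethoxyphenyl)-5,6,7,8-tetrahydroquinolin-6-yl]ethyl}-N-methyl-2-(trimethylsilyl)ethane-1-sulfonamide
Product: 16 (S)-2-[6-(3,4-dimethoxyphenyl)-5,6,7,8-tetrahydroquinolin-6-yl]-N-methylethan-1-amine (tortuosamine)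
Conditions: CsF, DMF, 95 °C; aqueous work-up
Reagents that add atoms: none
Why: fluoride-induced fragmentation of the SES sulfonamide (attack at silicon, loss of ethene and SO2) frees the secondary amine without any reductant, so the pyridine ring and the aryl methyl ethers should be untouched.

Step 10
Reactants: 16 (S)-2-[6-(3,4-dimethoxyphenyl)-5,6,7,8-tetrahydroquinolin-6-yl]-N-methylethan-1-amine
Product: 17 (S)-N-{2-[6-(3,4-dimethoxyphenyl)-5,6,7,8-tetrahydroquinolin-6-yl]ethyl}-N-methylformamide
Conditions: HCO2Et, reflux
Reagents that add atoms: ethyl formate, CCOC=O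
Why: N-formylation of the secondary amine by aminolysis of ethyl formate is chemoselective, since the pyridine nitrogen cannot be acylated irreversibly, and leaves C6 untouched.

Compound list
1 | N-methylprop-2-yn-1-amine (N-methylpropargylamine) | C#CCNC | starting material
2 | N-methyl-N-(prop-2-yn-1-yl)-2-(trimethylsilyl)ethane-1-sulfonamide | C#CCN(C)S(=O)(=O)CC[Si](C)(C)C | intermediate
3 | 6,7-dihydro-5H-cyclopenta[b]pyridin-5-one | O=C1CCc2ncccc12 | starting material
4 | lithium acetylide of 2 (formed in the flask) | [Li+].[C-]#CCN(C)S(=O)(=O)CC[Si](C)(C)C | intermediate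
5 | rac-N-[3-(5-hydroxy-6,7-dihydro-5H-cyclopenta[b]pyridin-5-yl)prop-2-yn-1-yl]-N-methyl-2-(trimethylsilyl)ethane-1-sulfonamide | OC1(CCc2ncccc12)C#CCN(C)S(=O)(=O)CC[Si](C)(C)C | intermediate
6 | rac-(Z)-N-[3-(5-hydroxy-6,7-dihydro-5H-cyclopenta[b]pyridin-5-yl)-3-(tributylstannyl)prop-2-en-1-yl]-N-methyl-2-(trimethylsilyl)ethane-1-sulfonamide | OC1(CCc2ncccc12)/C([Sn](CCCC)(CCCC)CCCC)=C/CN(C)S(=O)(=O)CC[Si](C)(C)C | intermediate
7 | 4-iodo-1,2-dimethoxybenzene | COc1ccc(I)cc1OC | starting material
8 | rac-(E)-N-[3-(3,4-dimethoxyphenyl)-3-(5-hydroxy-6,7-dihydro-5H-cyclopenta[b]pyridin-5-yl)prop-2-en-1-yl]-N-methyl-2-(trimethylsilyl)ethane-1-sulfonamide | OC1(CCc2ncccc12)/C(c1ccc(OC)c(OC)c1)=C/CN(C)S(=O)(=O)CC[Si](C)(C)C | intermediate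
9 | pyridinium bis(trifluoromethanesulfonyl)imide salt of 8 (formed in the flask) | OC1(CCc2[nH+]cccc12)/C(c1ccc(OC)c(OC)c1)=C/CN(C)S(=O)(=O)CC[Si](C)(C)C.O=S(=O)([N-]S(=O)(=O)C(F)(F)F)C(F)(F)F | intermediate
10 | (S)-N-{2-[6-(3,4-dimethoxyphenyl)-5-oxo-5,6,7,8-tetrahydroquinolin-6-yl]ethyl}-N-methyl-2-(trimethylsilyl)ethane-1-sulfonamide | COc1ccc([C@@]2(CCN(C)S(=O)(=O)CC[Si](C)(C)C)CCc3ncccc3C2=O)cc1OC | intermediate
11 | N-{2-[(6S)-6-(3,4-dimethoxyphenyl)-5-hydroxy-5,6,7,8-tetrahydroquinolin-6-yl]ethyl}-N-methyl-2-(trimethylsilyl)ethane-1-sulfonamide, both C5 epimers | COc1ccc([C@@]2(CCN(C)S(=O)(=O)CC[Si](C)(C)C)CCc3ncccc3C2O)cc1OC | intermediate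
12 | sodium alkoxide of 11 (formed in the flask) | COc1ccc([C@@]2(CCN(C)S(=O)(=O)CC[Si](C)(C)C)CCc3ncccc3C2[O-])cc1OC.[Na+] | intermediate
13 | sodium O-alkyl dithiocarbonate (xanthate salt) of 11 (formed in the flask) | COc1ccc([C@@]2(CCN(C)S(=O)(=O)CC[Si](C)(C)C)CCc3ncccc3C2OC(=S)[S-])cc1OC.[Na+] | intermediate
14 | O-[(6S)-6-(3,4-dimethoxyphenyl)-6-(2-{methyl[2-(trimethylsilyl)ethanesulfonyl]amino}ethyl)-5,6,7,8-tetrahydroquinolin-5-yl] S-methyl carbonodithioate, both C5 epimers | COc1ccc([C@@]2(CCN(C)S(=O)(=O)CC[Si](C)(C)C)CCc3ncccc3C2OC(=S)SC)cc1OC | intermediate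
15 | (S)-N-{2-[6-(3,4-dimethoxyphenyl)-5,6,7,8-tetrahydroquinolin-6-yl]ethyl}-N-methyl-2-(trimethylsilyl)ethane-1-sulfonamide | COc1ccc([C@@]2(CCN(C)S(=O)(=O)CC[Si](C)(C)C)CCc3ncccc3C2)cc1OC | intermediate
16 | (S)-2-[6-(3,4-dimethoxyphenyl)-5,6,7,8-tetrahydroquinolin-6-yl]-N-methylethan-1-amine (tortuosamine) | COc1ccc([C@@]2(CCNC)CCc3ncccc3C2)cc1OC | intermediate
17 | (S)-N-{2-[6-(3,4-dimethoxyphenyl)-5,6,7,8-tetrahydroquinolin-6-yl]ethyl}-N-methylformamide (N-formyltortuosamine, CNP0346821.1) | COc1ccc([C@@]2(CCN(C)C=O)CCc3ncccc3C2)cc1OC | target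

Total step count: 10
Longest linear sequence: 10 steps (1 → 2 → 5 → 6 → 8 → 10 → 11 → 14 → 15 → 16 → 17); 3 and 7 enter as commercial partners.

Steps most likely to fail

1. Step 5 (new method). What may go wrong: insufficient face discrimination at the planar cation; divergent behaviour of the two carbinol antipodes (one matched, one mismatched with the catalyst); or a racemic background shift within the achiral triflimide ion pair. Fallback, setting out from 8 and returning at 10: excess achiral TfOH in CH2Cl2 should promote the established acid-mediated semipinacol ring expansion of the 1-(1-arylvinyl)cycloalkanol to the racemic ketone F1. Preparative chromatography on a chiral stationary phase (SFC) then separates the (S)-enantiomer, which is 10. Stereocontrol thus changes from catalysis to resolution.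

2. Step 3. What may go wrong: arrest of the catalyst through binding of the pyridine nitrogen to ruthenium, or erosion of the regioselectivity for the carbinol-bearing carbon. Fallback, setting out from 5 and returning at 8: O-directed free-radical hydrostannation of 5 with Ph3SnH and catalytic Et3B/air in toluene, a chain process indifferent to the pyridine, should give the (Z)-α-triphenylstannyl allylic alcohol F2. Iododestannylation with I2 in CH2Cl2 converts it into the (Z)-alkenyl iodide F3 (which would equally be at hand from 6 and iodine). Suzuki–Miyaura coupling of F3 with commercial 3,4-dimethoxyphenylboronic acid (Pd(dppf)Cl2, K3PO4, dioxane/H2O) then delivers 8 with retention of geometry.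

3. Step 4. What may go wrong: slow transmetalation at the congested alkenylstannane, so that protodestannylation takes over. Fallback, setting out from 5 and returning at 8, tin-free: alkoxide-directed anti-arylmagnesiation of 5 with commercial 3,4-dimethoxyphenylmagnesium bromide (THF/toluene, gentle warming) forms the aryl–alkenyl bond by addition and passes through the five-membered alkenylmagnesium alkoxide chelate F4. Protonation with aq. NH4Cl gives 8 with the same E geometry. This is held in reserve because the magnesium-bearing carbon of F4 is adjacent to CH2–N(SO2R), so the lowest temperature that gives conversion is to be used to limit expulsion of the sulfonamide.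

Further compounds
F1 | step 5 | rac-N-{2-[6-(3,4-dimethoxyphenyl)-5-oxo-5,6,7,8-tetrahydroquinolin-6-yl]ethyl}-N-methyl-2-(trimethylsilyl)ethane-1-sulfonamide | COc1ccc(C2(CCN(C)S(=O)(=O)CC[Si](C)(C)C)CCc3ncccc3C2=O)cc1OC
F2 | step 3 | rac-(Z)-N-[3-(5-hydroxy-6,7-dihydro-5H-cyclopenta[b]pyridin-5-yl)-3-(triphenylstannyl)prop-2-en-1-yl]-N-methyl-2-(trimethylsilyl)ethane-1-sulfonamide | OC1(CCc2ncccc12)/C([Sn](c1ccccc1)(c1ccccc1)c1ccccc1)=C/CN(C)S(=O)(=O)CC[Si](C)(C)C
F3 | step 3 | rac-(Z)-N-[3-(5-hydroxy-6,7-dihydro-5H-cyclopenta[b]pyridin-5-yl)-3-iodoprop-2-en-1-yl]-N-methyl-2-(trimethylsilyl)ethane-1-sulfonamide | OC1(CCc2ncccc12)/C(I)=C/CN(C)S(=O)(=O)CC[Si](C)(C)C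
F4 | step 4 | spiro-fused alkenylmagnesium alkoxide chelate (2,5-dihydro-1,2-oxamagnesole) formed from 5 and the aryl Grignard reagent | [Mg]1OC2(CCc3ncccc32)C(c2ccc(OC)c(OC)c2)=C1CN(C)S(=O)(=O)CC[Si](C)(C)C
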